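## Retrosynthetic overview
- The molecule is a squalene-type bicyclic triterpenoid. The central CH2–CH2 bond (squalene C12–C13 type) is disconnected into an 11-iodo-3-oxo-drim-7-ene and an (R)-10,11-dihydroxyfarnesyl acetate. This bond is formed last, by an electrochemical Ni cross-electrophile coupling.
- The bicyclic half comes from the same (R)-diol acetate as the tail. Inversion at the carbinol gives the (S)-10,11-epoxide, and a Ti(III) radical cascade then forms ring A and ring B, giving the trans-decalin.
- Endgame on the bicycle: exocyclic alkene → Δ7 alkene, CH2OH → CH2I, 3-OH → 3-ketone.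
- The diol acetate is built from 8-hydroxygeranyl carbonate (geranyl acetate by allylic oxidation) and a C5 iodo-diol. The only stereochemical source is methyl (R)-2,2-dimethyl-1,3-dioxolane-4-carboxylate.

Assumptions: methyl (R)-2,2-dimethyl-1,3-dioxolane-4-carboxylate (from D-mannitol) and geranyl acetate are commercial. The absolute configuration is taken from the SMILES given.

## Route

**Step 1**
Reactants: 1, geranyl acetate
Product: 2, (2E,6E)-8-hydroxy-3,7-dimethylocta-2,6-dien-1-yl acetate
Conditions: SeO2 (5 mol%), t-BuOOH (2 equiv, in decane), CH2Cl2, 0 °C → rt, 12 h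
Reagents that add atoms: tert-butyl hydroperoxide, CC(C)(C)OO (source of the new O)
Why: Umbreit–Sharpless SeO2 allylic oxidation hits the electron-rich terminal alkene at the E-methyl (trans to the chain), so the E-allylic alcohol forms with no stereocenter created.

**Step 2**
Reactants: 2
Product: 3, (2E,6E)-8-(methoxycarbonyloxy)-3,7-dimethylocta-2,6-dien-1-yl acetate
Conditions: ClCO2Me (1.3 equiv), pyridine, CH2Cl2, 0 °C, 2 h
Reagents that add atoms: methyl chloroformate, ClC(=O)OC
Why: Acylation of the allylic alcohol gives a carbonate, a better Ni-allyl precursor than the acetate, so the two allylic positions are differentiated.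

**Step 3**
Reactants: 4, methyl (4R)-2,2-dimethyl-1,3-dioxolane-4-carboxylate
Product: 5, 2-[(4R)-2,2-dimethyl-1,3-dioxolan-4-yl]propan-2-ol
Conditions: MeMgBr (3.5 equiv), THF, −10 °C → rt, 3 h
Reagents that add atoms: methylmagnesium bromide, C[Mg]Br (two Me groups)
Why: Double Grignard addition to the ester gives the tertiary carbinol. The α-carbon is untouched, so the (R) center, which becomes C22 of the target, is retained.

**Step 4**
Reactants: 5
Product: 6, (2R)-3-methylbutane-1,2,3-triol
Conditions: Dowex 50W-X8 (H+), MeOH, 25 °C, 6 h; filter and evaporate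
Reagents that add atoms: none
Why: Acid-catalysed transketalization removes the acetonide; no bond to the stereocenter is changed.

**Step 5**
Reactants: 6
Product: 7, (3S)-4-iodo-2-methylbutane-2,3-diol
Conditions: PPh3 (1.2 equiv), I2 (1.2 equiv), imidazole (3 equiv), MeCN, 0 °C → rt, 3 h
Reagents that add atoms: iodine, II
Why: Garegg–Samuelsson iodination is selective for the unhindered primary OH over the secondary and tertiary ones. The CIP label changes to (S) only because iodine outranks carbon; the spatial arrangement is unchanged.

**Step 6**
Reactants: 3 and 7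
Product: 8, (2E,6E,10R)-10,11-dihydroxy-3,7,11-trimethyldodeca-2,6-dien-1-yl acetate
Conditions: NiBr2·diglyme (10 mol%), 4,4'-di-tert-butylbipyridine (10 mol%), Zn dust (3 equiv), DMA, 25 °C, 16 h; 7 (1.5 equiv)
Reagents that add atoms: none
Why: Ni-catalysed allyl–alkyl cross-electrophile coupling. The carbonate adds to Ni(0) faster than the acetate, the alkyl radical from the iodide recombines at the unhindered CH2 terminus, and the E-alkene is retained. The carbinol stereocenter is not involved, so 8 is the (R)-diol.

**Step 7**
Reactants: 8
Product: 9, (2E,6E)-9-[(2S)-3,3-dimethyloxiran-2-yl]-3,7-dimethylnona-2,6-dien-1-ol, i.e. (10S)-10,11-epoxyfarnesol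
Conditions: MsCl (1.1 equiv), Et3N, CH2Cl2, −20 °C, 2 h; then K2CO3 (3 equiv), MeOH, 0 °C → rt, 3 h (this also removes the acetate)
Reagents that add atoms: none (Ms leaves as MsO⁻; MeOH only cleaves the acetate)
Why: MsCl mesylates only the secondary OH. The tertiary alkoxide then closes the epoxide by intramolecular SN2 with inversion at the carbinol carbon, converting the (R)-diol into the (S)-epoxide (the natural (3S)-oxidosqualene sense, which gives the 3β-O/trans-decalin series).

**Step 8**
Reactants: 9
Product: 10, drim-8(12)-ene-3β,11-diol
Conditions: Cp2TiCl2 (20 mol%), Mn or Zn dust, 2,4,6-collidine·HCl, TMSCl, THF, 25 °C, 12 h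
Reagents that add atoms: none
Why: Ti(III) opens the epoxide to the tertiary radical, which cyclises 6-endo/6-endo through a chair–chair folding (radical epoxypolyene cyclization). This sets C5-H α, C10-Me β and C9-H α, with the side chain equatorial, all under the control of the (S)-epoxide. The tertiary C8 radical then terminates by Ti-mediated β-H loss to the exocyclic methylene.

**Step 9**
Reactants: 10
Product: 11, drim-7-ene-3β,11-diol
Conditions: Co(salen)Cl (5 mol%), PhSiH3 (10 mol%), toluene, 25 °C, 4 h
Reagents that add atoms: none
Why: Co–H hydrogen-atom transfer to the 1,1-disubstituted alkene gives the tertiary C8 radical. Co(II) then removes the more accessible C7-H rather than the hindered axial C9-H, giving the trisubstituted Δ7 alkene (MHAT isomerization). No stereocenter is touched.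

**Step 10**
Reactants: 11
Product: 12, 11-iododrim-7-en-3β-ol
Conditions: PPh3 (1.2 equiv), I2 (1.2 equiv), imidazole (3 equiv), CH2Cl2, 0 °C → rt, 2 h
Reagents that add atoms: iodine, II
Why: Appel-type iodination is selective for the primary alcohol; the equatorial 3β-OH, flanked by the gem-dimethyl group, is unreactive.

**Step 11**
Reactants: 12
Product: 13, 11-iododrim-7-en-3-one
Conditions: Dess–Martin periodinane (1.5 equiv), NaHCO3, CH2Cl2, 25 °C, 1 h
Reagents that add atoms: none
Why: Dess–Martin oxidation of the secondary alcohol to the ketone. The iodide and the alkene survive, and the C3 center is destroyed as intended.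

**Step 12**
Reactants: 13 (1.0 equiv) and 8 (1.5 equiv)
Product: 14, target
Conditions: NiBr2·diglyme (10 mol%), dtbbpy (10 mol%), NaI (0.5 equiv), nBu4NBF4, DMA, undivided cell, Zn(+) anode / carbon-felt(−) cathode, 4 mA constant current, 25 °C, 14 h
Reagents that add atoms: none
Why: Proposed new method: electroreductive tail-to-tail (squalene C12–C13) coupling of a β-branched bicyclic primary iodide with a farnesyl-type allylic acetate carrying a free vicinal diol. Cathodic Ni(0) adds to the allylic acetate to give a π-allyl-Ni(II), the primary alkyl radical (from Ni(I) iodine abstraction) is captured, and reductive elimination at the unsubstituted allyl terminus keeps the E-alkenes. The closest known reaction is Ni-catalysed allyl–alkyl cross-electrophile coupling of allylic acetates with alkyl halides. Here it is applied to a neopentyl-like bicyclic iodide, a polyene with two trisubstituted alkenes, a ketone and an unprotected diol. No new stereocenter forms; all four stereocenters are already set.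

## Compound list
1 | geranyl acetate | CC(=O)OC/C=C(\C)CCC=C(C)C | starting material
2 | (2E,6E)-8-hydroxygeranyl acetate | CC(=O)OC/C=C(\C)CC/C=C(\C)CO | intermediate
3 | 8-(methoxycarbonyloxy)geranyl acetate | CC(=O)OC/C=C(\C)CC/C=C(\C)COC(=O)OC | intermediate
4 | methyl (4R)-2,2-dimethyl-1,3-dioxolane-4-carboxylate | COC(=O)[C@H]1COC(C)(C)O1 | starting material
5 | 2-[(4R)-2,2-dimethyl-1,3-dioxolan-4-yl]propan-2-ol | CC1(C)OC[C@@H](O1)C(C)(C)O | intermediate
6 | (2R)-3-methylbutane-1,2,3-triol | OC[C@@H](O)C(C)(C)O | intermediate
7 | (3S)-4-iodo-2-methylbutane-2,3-diol | IC[C@@H](O)C(C)(C)O | intermediate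
8 | (2E,6E,10R)-10,11-dihydroxyfarnesyl acetate | CC(=O)OC/C=C(\C)CC/C=C(\C)CC[C@@H](O)C(C)(C)O | intermediate
9 | (10S)-10,11-epoxyfarnesol | OC/C=C(\C)CC/C=C(\C)CC[C@@H]1OC1(C)C | intermediate
10 | drim-8(12)-ene-3β,11-diol | C=C1CC[C@H]2C(C)(C)[C@@H](O)CC[C@]2(C)[C@H]1CO | intermediate
11 | drim-7-ene-3β,11-diol | CC1=CC[C@H]2C(C)(C)[C@@H](O)CC[C@]2(C)[C@H]1CO | intermediate
12 | 11-iododrim-7-en-3β-ol | CC1=CC[C@H]2C(C)(C)[C@@H](O)CC[C@]2(C)[C@H]1CI | intermediate
13 | 11-iododrim-7-en-3-one | CC1=CC[C@H]2C(C)(C)C(=O)CC[C@]2(C)[C@H]1CI | intermediate
14 | target, C30H50O3 | CC1=CC[C@H]2C(C)(C)C(=O)CC[C@]2(C)[C@H]1CC/C=C(\C)CC/C=C(\C)CC[C@@H](O)C(C)(C)O | target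

## Totals
Total steps: 12. Longest linear sequence: 10 (4 → 5 → 6 → 7 → 8 → 9 → 10 → 11 → 12 → 13 → 14, i.e. steps 3–12).

## Three steps most likely to fail
1. **Step 12 (proposed new coupling).** Risks are homoallyl-radical ring expansion of the C11 radical, α/γ allyl selectivity, and homocoupling of the allylic acetate.
   - Fallback: a polar organometallic coupling. Protect the 3-OH of 12 as TBS, make the Grignard, and couple with the acetonide-protected allylic phosphate of 8 using Li2CuCl4 catalysis (Kochi-type SN2). Then remove the TBS, oxidise with Dess–Martin and remove the acetonide.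
2. **Step 6.** The carbonate and the C1 acetate compete in the Ni coupling, and the β-hydroxy alkyl iodide may eliminate or cyclise.
   - Fallback: make the a9–a10 bond by a different method. Convert 2 to the allylic sulfone, alkylate its anion with the epoxide from 6 (TsCl, then K2CO3) under BF3 activation, then remove the sulfone with Pd/LiBHEt3.
3. **Step 9.** Co–H isomerization may give some Δ8(9) alkene instead of Δ7.
   - Fallback: add HCl to the exocyclic alkene of 10 to form the axial tertiary chloride, then do an E2 elimination with a bulky base, which removes the accessible axial H-7 to give Δ7.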